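**Strategy.** Ring C (C1–C4, C4a, C9a; decahydrofluorene numbering) is opened at C4–C4a. Because C4a is α and C9a β to C4b when C4b is an ester carbon, and C1–C4 is a meso-derived syn-dimethyl chain ending in CH2Br, one Michael-initiated ring closure builds ring C: a RAMP-hydrazone azaenolate adds to C9a of a 7-bromo-enoate and the resulting ester enolate alkylates C4, setting C9a and C4a. Rings A and B then arise by an intramolecular Diels–Alder reaction of a (Z)-enyne diene on C4a with an enal on C9a, and the cyclophane by Ullmann etherification followed by ammonia-induced hydroxylactam formation.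

Key step: step 7

Remark: core carbons carry decahydrofluorene numbers (ring C = C1–C4, C4a, C9a; ring B = C4a, C4b, C8a, C9, C9a; ring A = C4b, C5–C8, C8a), lactam carbons are C2'–C5', and the alkylation of step 18 is assumed to give both C3' epimers, which are carried on as a mixture because this centre equilibrates in step 20.

Step 1
Reactants: 1 meso-2,4-dimethylglutaric anhydride
Product: 2 (2R,4S)-5-methoxy-2,4-dimethyl-5-oxopentanoic acid
Conditions: MeOH (10 equiv), (DHQD)2AQN (10 mol%), Et2O, −30 °C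
Reagents that add atoms: methanol CO
Why: Cinchona-alkaloid-catalysed alcoholysis desymmetrises the meso anhydride by selecting one enantiotopic carbonyl, which fixes both methyl-bearing centres (future C1 and C3); should the opposite sense be found, (DHQ)2AQN or reduction of the ester instead of the acid in step 2 leads into the same series.

Step 2
Reactants: 2 (2R,4S)-5-methoxy-2,4-dimethyl-5-oxopentanoic acid
Product: 3 methyl (2S,4R)-5-hydroxy-2,4-dimethylpentanoate
Conditions: BH3·SMe2, THF, 0 °C → rt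
Reagents that add atoms: none
Why: Borane reduces the carboxylic acid chemoselectively in the presence of the methyl ester (acyloxyborane pathway) and leaves both stereocentres untouched.

Step 3
Reactants: 3 methyl (2S,4R)-5-hydroxy-2,4-dimethylpentanoate
Product: 4 methyl (2S,4R)-5-bromo-2,4-dimethylpentanoate
Conditions: CBr4, PPh3, CH2Cl2, 0 °C
Reagents that add atoms: tetrabromomethane BrC(Br)(Br)Br
Why: Appel bromination converts the primary alcohol into the bromide (future C4) under neutral conditions that do not epimerise the ester α-centre.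

Step 4
Reactants: 4 methyl (2S,4R)-5-bromo-2,4-dimethylpentanoate
Product: 5 (2S,4R)-5-bromo-2,4-dimethylpentanal
Conditions: i-Bu2AlH (1.1 equiv), CH2Cl2, −78 °C
Reagents that add atoms: none
Why: Partial ester reduction stops at the tetrahedral aluminium hemiacetal at low temperature and releases the aldehyde on work-up, which is used at once to avoid α-epimerisation.

Step 5
Reactants: 5 (2S,4R)-5-bromo-2,4-dimethylpentanal
Product: 6 methyl (2E,4S,6R)-7-bromo-4,6-dimethylhept-2-enoate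
Conditions: Ph3P=CHCO2Me, CH2Cl2, rt
Reagents that add atoms: methyl (triphenylphosphoranylidene)acetate COC(=O)C=P(c1ccccc1)(c1ccccc1)c1ccccc1
Why: Wittig olefination with the stabilised ylide should give the (E)-enoate under neutral conditions that keep the γ-centre (C1) intact.

Step 6
Reactants: 7 (R)-1-amino-2-(methoxymethyl)pyrrolidine (RAMP); 8 acetaldehyde
Product: 9 (E)-N-[(2R)-2-(methoxymethyl)pyrrolidin-1-yl]ethanimine (acetaldehyde RAMP hydrazone)
Conditions: Et2O, MgSO4, 0 °C → rt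
Reagents that add atoms: none
Why: Condensation of the hydrazine with the aldehyde gives the (E)-hydrazone (hydrazone formation).

Step 7
Reactants: 6 methyl (2E,4S,6R)-7-bromo-4,6-dimethylhept-2-enoate; 9 acetaldehyde RAMP hydrazone
Product: 11 methyl (1R,2R,3S,5R)-2-{(2E)-2-[(2R)-2-(methoxymethyl)pyrrolidin-1-ylimino]ethyl}-3,5-dimethylcyclohexane-1-carboxylate, via Michael adduct lithium ester enolate 10 (not isolated)
Conditions: 9, LiN(i-Pr)2 (1.05 equiv), THF, 0 °C; then 6, −78 °C; then DMPU (4 equiv), −78 °C → rt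
Reagents that add atoms: none
Why: LiN(i-Pr)2 converts hydrazone 9 into its lithium azaenolate, which adds 1,4 to the (E)-enoate 6 at C9a through a closed, lithium-bridged transition state (azaenolate nitrogen–Li–ester carbonyl, s-cis enoate) to give the ester enolate 10, and on warming with DMPU this enolate displaces the primary bromide and forms the C4–C4a bond. The closest known reaction type is the asymmetric Michael-initiated ring closure of SAMP/RAMP-hydrazone azaenolates with ω-bromo-2-alkenoates, which gives trans-2-substituted cycloalkanecarboxylates. Ring C is closed in the 6-exo-tet mode. C9a is set by the RAMP auxiliary, whose methoxymethyl-chelated lithium delivers the enoate to one azaenolate face and thereby fixes the enoate face (reagent control over the weak bias of the neighbouring C1 methyl centre; the sense is assigned from the closed transition-state model, and SAMP would serve if it proved opposite), while C4a is set in a chair transition state with both methyl groups, the C9a side chain and the ester enolate equatorial, that is trans to C9a, and being α to the ester it can also be equilibrated to this all-equatorial arrangement. The step needs 1,4-addition to outrun 1,2-addition and direct SN2 attack of the azaenolate on CH2Br, which the soft delocalised azaenolate at −78 °C should secure, and it needs ring closure to follow the Michael step, which is secured because the ester enolate alkylates the unactivated bromide only on warming with DMPU.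

Step 8
Reactants: 11 methyl (1R,2R,3S,5R)-2-{(2E)-2-[(2R)-2-(methoxymethyl)pyrrolidin-1-ylimino]ethyl}-3,5-dimethylcyclohexane-1-carboxylate
Product: 12 (1R,2R,3S,5R)-2-{(2E)-2-[(2R)-2-(methoxymethyl)pyrrolidin-1-ylimino]ethyl}-3,5-dimethylcyclohexane-1-carbaldehyde
Conditions: i-Bu2AlH (1.1 equiv), toluene, −78 °C
Reagents that add atoms: none
Why: Partial reduction of the ester gives the C4b aldehyde while the hydrazone, inert to the hydride at −78 °C, serves as protecting group of the second aldehyde; C4a keeps its equatorial (thermodynamic) configuration.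

Step 9
Reactants: 12 (1R,2R,3S,5R)-2-{(2E)-2-[(2R)-2-(methoxymethyl)pyrrolidin-1-ylimino]ethyl}-3,5-dimethylcyclohexane-1-carbaldehyde
Product: 13 (2E)-3-[(1S,2R,3S,5R)-2-{(2E)-2-[(2R)-2-(methoxymethyl)pyrrolidin-1-ylimino]ethyl}-3,5-dimethylcyclohexyl]prop-2-enal
Conditions: Ph3P=CHCHO, toluene, 80 °C
Reagents that add atoms: (triphenylphosphoranylidene)acetaldehyde O=CC=P(c1ccccc1)(c1ccccc1)c1ccccc1
Why: Wittig olefination with the stabilised formylmethylene ylide should give the (E)-enal and so installs the C4b=C5 alkene.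

Step 10
Reactants: 13 (2E)-3-[(1S,2R,3S,5R)-2-{(2E)-2-[(2R)-2-(methoxymethyl)pyrrolidin-1-ylimino]ethyl}-3,5-dimethylcyclohexyl]prop-2-enal
Product: 14 (E)-2-[(1R,2S,4R,6S)-4,6-dimethyl-2-[(1E,3Z)-6-(triisopropylsilyl)hexa-1,3-dien-5-yn-1-yl]cyclohexyl]-N-[(2R)-2-(methoxymethyl)pyrrolidin-1-yl]ethanimine
Conditions: i-Pr3SiC≡CCH2Si(i-Pr)3, n-BuLi, THF, −20 °C; then 13, −78 °C → rt
Reagents that add atoms: 1,3-bis(triisopropylsilyl)propyne CC(C)[Si](C(C)C)(C(C)C)CC#C[Si](C(C)C)(C(C)C)C(C)C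
Why: Peterson olefination with the lithiated bis-silylpropyne adds 1,2 to the enal and the β-silyl alkoxide eliminates to the (Z)-enyne, so that the diene terminus C7 carries its alkynyl group cis.

Step 11
Reactants: 14 (E)-2-[(1R,2S,4R,6S)-4,6-dimethyl-2-[(1E,3Z)-6-(triisopropylsilyl)hexa-1,3-dien-5-yn-1-yl]cyclohexyl]-N-[(2R)-2-(methoxymethyl)pyrrolidin-1-yl]ethanimine
Product: 15 2-[(1R,2S,4R,6S)-4,6-dimethyl-2-[(1E,3Z)-6-(triisopropylsilyl)hexa-1,3-dien-5-yn-1-yl]cyclohexyl]acetaldehyde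
Conditions: saturated aqueous oxalic acid, Et2O, rt
Reagents that add atoms: water O
Why: Mild biphasic acid hydrolysis cleaves the hydrazone C=N without touching the dienyne or the silyl alkyne, and the auxiliary is recovered from the aqueous phase.

Step 12
Reactants: 15 2-[(1R,2S,4R,6S)-4,6-dimethyl-2-[(1E,3Z)-6-(triisopropylsilyl)hexa-1,3-dien-5-yn-1-yl]cyclohexyl]acetaldehyde
Product: 17 (1R,2E)-1-[(1R,2S,4R,6S)-4,6-dimethyl-2-[(1E,3Z)-6-(triisopropylsilyl)hexa-1,3-dien-5-yn-1-yl]cyclohexyl]-4-oxobut-2-en-1-yl benzoate, via α-benzoyloxy aldehyde 16 (not isolated)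
Conditions: (S)-α,α-diphenylprolinol trimethylsilyl ether (10 mol%), (PhCO2)2 (1.1 equiv), hydroquinone (10 mol%), THF, 0 °C; filtration through SiO2; then Ph3P=CHCHO (2 equiv), CH2Cl2, rt
Reagents that add atoms: dibenzoyl peroxide O=C(OOC(=O)c1ccccc1)c1ccccc1; (triphenylphosphoranylidene)acetaldehyde O=CC=P(c1ccccc1)(c1ccccc1)c1ccccc1
Why: Enamine-catalysed α-benzoyloxylation sets C9 under catalyst control, because the bulky diarylmethyl group shields one face of the (E)-enamine and the peroxide delivers the benzoate to the other, and the labile α-acyloxy aldehyde is homologated at once by Wittig olefination to the (E)-enal dienophile.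

Step 13
Reactants: 17 (1R,2E)-1-[(1R,2S,4R,6S)-4,6-dimethyl-2-[(1E,3Z)-6-(triisopropylsilyl)hexa-1,3-dien-5-yn-1-yl]cyclohexyl]-4-oxobut-2-en-1-yl benzoate
Product: 18 8-formyl-1,3-dimethyl-7-[(triisopropylsilyl)ethynyl]-2,3,4,4a,4b,7,8,8a,9,9a-decahydro-1H-fluoren-9-yl benzoate (nine core stereocentres as in 30)
Conditions: Me2AlCl (1.2 equiv), CH2Cl2, −78 → −20 °C
Reagents that add atoms: none
Why: Lewis-acid-promoted type 1 intramolecular Diels–Alder reaction in which the complexed enal adds endo to the diene held with H-4a eclipsing it (minimal allylic strain) on the face fixed by the trans-diequatorial ring C arms, which should give the trans-anti-trans fused rings B and A and set C4b, C8a and C8, while the alkynyl group, inside in the s-cis (Z)-diene and small because it is sp-hybridised, ends trans to C4a at C7.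

Step 14
Reactants: 18 8-formyl-1,3-dimethyl-7-[(triisopropylsilyl)ethynyl]-2,3,4,4a,4b,7,8,8a,9,9a-decahydro-1H-fluoren-9-yl benzoate
Product: 19 ethyl 3-{9-(benzoyloxy)-1,3-dimethyl-7-[(triisopropylsilyl)ethynyl]-2,3,4,4a,4b,7,8,8a,9,9a-decahydro-1H-fluoren-8-yl}-3-oxopropanoate (core as in 30)
Conditions: N2CHCO2Et, SnCl2 (10 mol%), CH2Cl2, rt
Reagents that add atoms: ethyl diazoacetate CCOC(=O)C=[N+]=[N-]
Why: Roskamp homologation (Lewis-acid-catalysed addition of the diazoester to the aldehyde, 1,2-hydride shift and loss of N2) gives the β-keto ester without base, so C8 is not epimerised.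

Step 15
Reactants: 19 ethyl 3-{9-(benzoyloxy)-1,3-dimethyl-7-[(triisopropylsilyl)ethynyl]-2,3,4,4a,4b,7,8,8a,9,9a-decahydro-1H-fluoren-8-yl}-3-oxopropanoate
Product: 21 ethyl 3-(7-ethynyl-9-hydroxy-1,3-dimethyl-2,3,4,4a,4b,7,8,8a,9,9a-decahydro-1H-fluoren-8-yl)-3-oxopropanoate (core as in 30), via terminal alkyne benzoate 20 (not isolated)
Conditions: Bu4NF, THF, 0 °C; then K2CO3 (0.5 equiv), EtOH, rt
Reagents that add atoms: none
Why: Fluoride cleaves the alkynyl C–Si bond and base-catalysed transesterification with ethanol removes the benzoate, the β-keto ester being protected as its enolate against retro-Claisen cleavage.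

Step 16
Reactants: 21 ethyl 3-(7-ethynyl-9-hydroxy-1,3-dimethyl-2,3,4,4a,4b,7,8,8a,9,9a-decahydro-1H-fluoren-8-yl)-3-oxopropanoate
Product: 22 ethyl 3-(7-ethenyl-9-hydroxy-1,3-dimethyl-2,3,4,4a,4b,7,8,8a,9,9a-decahydro-1H-fluoren-8-yl)-3-oxopropanoate (core as in 30)
Conditions: H2 (1 atm), Pd/CaCO3 poisoned with Pb(OAc)2, quinoline, EtOAc, rt
Reagents that add atoms: none
Why: Semihydrogenation over poisoned palladium stops at the vinyl group and should leave the ring A cis-alkene untouched.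

Step 17
Reactants: 23 (4-iodophenyl)acetic acid
Product: 26 1-bromo-3-(4-iodophenyl)propan-2-one, via (4-iodophenyl)acetyl chloride 24 (not isolated), via 1-diazo-3-(4-iodophenyl)propan-2-one 25 (not isolated)
Conditions: (COCl)2, DMF (cat.), CH2Cl2, rt; then CH2N2, Et3N, Et2O, 0 °C; then 48% aqueous HBr, 0 °C
Reagents that add atoms: diazomethane C=[N+]=[N-]; hydrogen bromide Br
Why: Arndt–Eistert-type sequence in which the acid chloride acylates diazomethane and the diazoketone is hydrobrominated with loss of N2, which places the bromine only on the new methylene.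

Step 18
Reactants: 22 ethyl 3-(7-ethenyl-9-hydroxy-1,3-dimethyl-2,3,4,4a,4b,7,8,8a,9,9a-decahydro-1H-fluoren-8-yl)-3-oxopropanoate; 26 1-bromo-3-(4-iodophenyl)propan-2-one
Product: 27 ethyl 2-[(7-ethenyl-9-hydroxy-1,3-dimethyl-2,3,4,4a,4b,7,8,8a,9,9a-decahydro-1H-fluoren-8-yl)carbonyl]-5-(4-iodophenyl)-4-oxopentanoate (core as in 30; both C3' epimers)
Conditions: K2CO3, acetone, 0 °C → rt
Reagents that add atoms: none
Why: SN2 C-alkylation of the β-keto ester enolate with the reactive α-bromoketone gives the 2-acyl-1,4-diketone, whose new enolisable centre is left uncontrolled because it is set in step 20.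

Step 19
Reactants: 27 ethyl 2-[(7-ethenyl-9-hydroxy-1,3-dimethyl-2,3,4,4a,4b,7,8,8a,9,9a-decahydro-1H-fluoren-8-yl)carbonyl]-5-(4-iodophenyl)-4-oxopentanoate
Product: 28 macrocyclic aryl ether keto ester (13-membered para-cyclophane closed between O-9 and the arene; core as in 30; both C3' epimers)
Conditions: CuI (20 mol%), 3,4,7,8-tetramethyl-1,10-phenanthroline (40 mol%), Cs2CO3 (3 equiv), 4 Å molecular sieves, toluene (0.001 M), 110 °C
Reagents that add atoms: none
Why: Ullmann-type intramolecular C–O coupling of the secondary alkoxide with the aryl iodide closes the cyclophane with retention at C9, high dilution and the cis disposition of O-9 and the C8 side chain on ring B favouring ring closure over oligomerisation.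

Step 20
Reactants: 28 macrocyclic aryl ether keto ester
Product: 30 target, via macrocyclic keto amide 29 (not isolated)
Conditions: NH3 (7 M in MeOH), H2O, sealed tube, 100 °C
Reagents that add atoms: ammonia N
Why: Ammonolysis of the ester and addition of the amide nitrogen to the benzyl ketone give the 5-hydroxypyrrolidin-2-one (lactamisation by hemiaminal formation), C3' equilibrating through the β-dicarbonyl enol and C5' by ring–chain tautomerism so that both should settle under thermodynamic control in the strained macrocycle, where a Paal–Knorr pyrrole would be prohibitively strained.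

**Compound list**

1 | meso-2,4-dimethylglutaric anhydride, (3R,5S)-3,5-dimethyloxane-2,6-dione | O=C1OC(=O)[C@H](C)C[C@@H]1C | starting material
2 | (2R,4S)-5-methoxy-2,4-dimethyl-5-oxopentanoic acid | OC(=O)[C@H](C)C[C@H](C)C(=O)OC | intermediate
3 | methyl (2S,4R)-5-hydroxy-2,4-dimethylpentanoate | OC[C@H](C)C[C@H](C)C(=O)OC | intermediate
4 | methyl (2S,4R)-5-bromo-2,4-dimethylpentanoate | BrC[C@H](C)C[C@H](C)C(=O)OC | intermediate
5 | (2S,4R)-5-bromo-2,4-dimethylpentanal | BrC[C@H](C)C[C@H](C)C=O | intermediate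
6 | methyl (2E,4S,6R)-7-bromo-4,6-dimethylhept-2-enoate | BrC[C@H](C)C[C@H](C)/C=C/C(=O)OC | intermediate
7 | (R)-1-amino-2-(methoxymethyl)pyrrolidine (RAMP) | NN1CCC[C@@H]1COC | starting material
8 | acetaldehyde | CC=O | starting material
9 | (E)-N-[(2R)-2-(methoxymethyl)pyrrolidin-1-yl]ethanimine | C/C=N/N1CCC[C@@H]1COC | intermediate
10 | lithium ester enolate of the acyclic Michael adduct (C9a set, C–Br intact) | BrC[C@H](C)C[C@H](C)[C@@H](C/C=N/N1CCC[C@@H]1COC)C=C([O-])OC.[Li+] | intermediate (not isolated)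
11 | methyl (1R,2R,3S,5R)-2-{(2E)-2-[(2R)-2-(methoxymethyl)pyrrolidin-1-ylimino]ethyl}-3,5-dimethylcyclohexane-1-carboxylate | COC(=O)[C@@H]1C[C@H](C)C[C@H](C)[C@H]1C/C=N/N1CCC[C@@H]1COC | intermediate
12 | (1R,2R,3S,5R)-2-{(2E)-2-[(2R)-2-(methoxymethyl)pyrrolidin-1-ylimino]ethyl}-3,5-dimethylcyclohexane-1-carbaldehyde | O=C[C@@H]1C[C@H](C)C[C@H](C)[C@H]1C/C=N/N1CCC[C@@H]1COC | intermediate
13 | (2E)-3-[(1S,2R,3S,5R)-2-{(2E)-2-[(2R)-2-(methoxymethyl)pyrrolidin-1-ylimino]ethyl}-3,5-dimethylcyclohexyl]prop-2-enal | O=C/C=C/[C@@H]1C[C@H](C)C[C@H](C)[C@H]1C/C=N/N1CCC[C@@H]1COC | intermediate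
14 | (E)-2-[(1R,2S,4R,6S)-4,6-dimethyl-2-[(1E,3Z)-6-(triisopropylsilyl)hexa-1,3-dien-5-yn-1-yl]cyclohexyl]-N-[(2R)-2-(methoxymethyl)pyrrolidin-1-yl]ethanimine | CC(C)[Si](C(C)C)(C(C)C)C#C/C=C\C=C\[C@@H]1C[C@H](C)C[C@H](C)[C@H]1C/C=N/N1CCC[C@@H]1COC | intermediate
15 | 2-[(1R,2S,4R,6S)-4,6-dimethyl-2-[(1E,3Z)-6-(triisopropylsilyl)hexa-1,3-dien-5-yn-1-yl]cyclohexyl]acetaldehyde | CC(C)[Si](C(C)C)(C(C)C)C#C/C=C\C=C\[C@@H]1C[C@H](C)C[C@H](C)[C@H]1CC=O | intermediate
16 | (1S)-1-[(1R,2S,4R,6S)-4,6-dimethyl-2-[(1E,3Z)-6-(triisopropylsilyl)hexa-1,3-dien-5-yn-1-yl]cyclohexyl]-2-oxoethyl benzoate | CC(C)[Si](C(C)C)(C(C)C)C#C/C=C\C=C\[C@@H]1C[C@H](C)C[C@H](C)[C@H]1[C@H](OC(=O)c1ccccc1)C=O | intermediate (not isolated)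
17 | (1R,2E)-1-[(1R,2S,4R,6S)-4,6-dimethyl-2-[(1E,3Z)-6-(triisopropylsilyl)hexa-1,3-dien-5-yn-1-yl]cyclohexyl]-4-oxobut-2-en-1-yl benzoate | CC(C)[Si](C(C)C)(C(C)C)C#C/C=C\C=C\[C@@H]1C[C@H](C)C[C@H](C)[C@H]1[C@H](OC(=O)c1ccccc1)/C=C/C=O | intermediate
18 | 8-formyl-1,3-dimethyl-7-[(triisopropylsilyl)ethynyl]-2,3,4,4a,4b,7,8,8a,9,9a-decahydro-1H-fluoren-9-yl benzoate (nine core stereocentres as in 30) | CC(C)[Si](C(C)C)(C(C)C)C#C[C@@H]1C=C[C@H]2[C@@H]3C[C@H](C)C[C@H](C)[C@H]3[C@H](OC(=O)c4ccccc4)[C@@H]2[C@H]1C=O | intermediate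
19 | ethyl 3-{9-(benzoyloxy)-1,3-dimethyl-7-[(triisopropylsilyl)ethynyl]-2,3,4,4a,4b,7,8,8a,9,9a-decahydro-1H-fluoren-8-yl}-3-oxopropanoate (core as in 30) | CC(C)[Si](C(C)C)(C(C)C)C#C[C@@H]1C=C[C@H]2[C@@H]3C[C@H](C)C[C@H](C)[C@H]3[C@H](OC(=O)c4ccccc4)[C@@H]2[C@H]1C(=O)CC(=O)OCC | intermediate
20 | ethyl 3-[9-(benzoyloxy)-7-ethynyl-1,3-dimethyl-2,3,4,4a,4b,7,8,8a,9,9a-decahydro-1H-fluoren-8-yl]-3-oxopropanoate (core as in 30) | C#C[C@@H]1C=C[C@H]2[C@@H]3C[C@H](C)C[C@H](C)[C@H]3[C@H](OC(=O)c4ccccc4)[C@@H]2[C@H]1C(=O)CC(=O)OCC | intermediate (not isolated)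
21 | ethyl 3-(7-ethynyl-9-hydroxy-1,3-dimethyl-2,3,4,4a,4b,7,8,8a,9,9a-decahydro-1H-fluoren-8-yl)-3-oxopropanoate (core as in 30) | C#C[C@@H]1C=C[C@H]2[C@@H]3C[C@H](C)C[C@H](C)[C@H]3[C@H](O)[C@@H]2[C@H]1C(=O)CC(=O)OCC | intermediate
22 | ethyl 3-(7-ethenyl-9-hydroxy-1,3-dimethyl-2,3,4,4a,4b,7,8,8a,9,9a-decahydro-1H-fluoren-8-yl)-3-oxopropanoate (core as in 30) | C=C[C@@H]1C=C[C@H]2[C@@H]3C[C@H](C)C[C@H](C)[C@H]3[C@H](O)[C@@H]2[C@H]1C(=O)CC(=O)OCC | intermediate
23 | (4-iodophenyl)acetic acid | OC(=O)Cc1ccc(I)cc1 | starting material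
24 | (4-iodophenyl)acetyl chloride | ClC(=O)Cc1ccc(I)cc1 | intermediate (not isolated)
25 | 1-diazo-3-(4-iodophenyl)propan-2-one | [N-]=[N+]=CC(=O)Cc1ccc(I)cc1 | intermediate (not isolated)
26 | 1-bromo-3-(4-iodophenyl)propan-2-one | BrCC(=O)Cc1ccc(I)cc1 | intermediate
27 | ethyl 2-[(7-ethenyl-9-hydroxy-1,3-dimethyl-2,3,4,4a,4b,7,8,8a,9,9a-decahydro-1H-fluoren-8-yl)carbonyl]-5-(4-iodophenyl)-4-oxopentanoate (core as in 30; both C3' epimers) | C=C[C@@H]1C=C[C@H]2[C@@H]3C[C@H](C)C[C@H](C)[C@H]3[C@H](O)[C@@H]2[C@H]1C(=O)C(CC(=O)Cc4ccc(I)cc4)C(=O)OCC | intermediate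
28 | macrocyclic aryl ether keto ester (13-membered para-cyclophane; core as in 30; both C3' epimers) | C=C[C@@H]1C=C[C@H]2[C@@H]3C[C@H](C)C[C@H](C)[C@H]3[C@@H]3Oc4ccc(cc4)CC(=O)CC(C(=O)OCC)C(=O)[C@@H]1[C@H]23 | intermediate
29 | macrocyclic primary keto amide (core as in 30; both C3' epimers) | C=C[C@@H]1C=C[C@H]2[C@@H]3C[C@H](C)C[C@H](C)[C@H]3[C@@H]3Oc4ccc(cc4)CC(=O)CC(C(N)=O)C(=O)[C@@H]1[C@H]23 | intermediate (not isolated)
30 | target | C=C[C@@H]1C=C[C@H]2[C@@H]3C[C@H](C)C[C@H](C)[C@H]3[C@@H]3Oc4ccc(cc4)C[C@@]4(O)C[C@H](C(=O)N4)C(=O)[C@@H]1[C@H]23 | target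

**Step count.** Total: 20 steps. Longest linear sequence: 18 steps (steps 1–5, 7–16 and 18–20, from 1 to 30); steps 6 and 17 make the two side fragments.

**Steps most likely to fail**

Step 7. The azaenolate may be alkylated by the primary bromide before it adds to the enoate, or the auxiliary may fail to override the neighbouring methyl centre, so that facial selectivity at C9a erodes. The fallback separates the two events and sets C9a with an oxazolidinone auxiliary. It sets out from 5: Horner–Wadsworth–Emmons reaction with diethyl [2-(4-benzyl-2-oxo-oxazolidin-3-yl)-2-oxoethyl]phosphonate (enantiomer leading to the (3R)-adduct F2; LiCl, i-Pr2NEt, MeCN) would give 4-benzyl-3-[(2E,4S,6R)-7-bromo-4,6-dimethylhept-2-enoyl]oxazolidin-2-one F1. Conjugate addition of vinylmagnesium bromide with CuBr·SMe2 at −78 °C, anti to the benzyl group of the chelated s-cis imide, would give 4-benzyl-3-[(3R,4S,6R)-7-bromo-3-ethenyl-4,6-dimethylheptanoyl]oxazolidin-2-one F2. Methanolysis with MeOMgBr would give methyl (3R,4S,6R)-7-bromo-3-ethenyl-4,6-dimethylheptanoate F3, and KN(SiMe3)2 in THF would close ring C by the same C4–C4a enolate alkylation to methyl (1R,2R,3S,5R)-2-ethenyl-3,5-dimethylcyclohexane-1-carboxylate F4. Hydroboration with 9-BBN and oxidation with NaBO3 would give methyl (1R,2R,3S,5R)-2-(2-hydroxyethyl)-3,5-dimethylcyclohexane-1-carboxylate F5, periodinane oxidation methyl (1R,2R,3S,5R)-3,5-dimethyl-2-(2-oxoethyl)cyclohexane-1-carboxylate F6, and condensation with 7 comes back to the route at 11.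

Step 13. The cis-alkynyl group may disfavour the s-cis diene enough that the cycloaddition becomes slow and polymerisation of the enal or exo addition competes. The fallback uses an unhindered (E,E)-diene and corrects C7 afterwards by epimerisation of an aldehyde. It sets out from 13: Horner–Wadsworth–Emmons reaction with triethyl phosphonoacetate would give ethyl (2E,4E)-5-[(1S,2R,3S,5R)-2-{(2E)-2-[(2R)-2-(methoxymethyl)pyrrolidin-1-ylimino]ethyl}-3,5-dimethylcyclohexyl]penta-2,4-dienoate F7, i-Bu2AlH the dienol F8 and t-BuMe2SiCl with imidazole the silyl ether F9. Oxalic acid hydrolysis as in step 11 would give the aldehyde F10, and the conditions of step 12 the benzoyloxy enal F11. The Me2AlCl-promoted intramolecular Diels–Alder reaction should then give the tricyclic aldehyde F12 with the silyloxymethyl group at C7 cis to C4a, and Roskamp homologation the β-keto ester F13. Bu4NF followed by K2CO3 in EtOH would give the diol F14; selective oxidation of the primary alcohol (TEMPO, PhI(OAc)2) would give the cis aldehyde F15, which brief treatment with DBU should epimerise at C7 to the all-equatorial trans aldehyde F16. Methylenation with Ph3P=CH2 comes back to the route at 22.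

Step 19. Intermolecular coupling to oligomers or C-arylation of the β-keto ester enolate may outpace closure of the strained 13-membered ring. The fallback closes the ether by nitro-activated nucleophilic aromatic substitution and removes the nitro group afterwards. It sets out from 22: alkylation as in step 18 with 1-bromo-3-(4-fluoro-3-nitrophenyl)propan-2-one F17, made from (4-fluoro-3-nitrophenyl)acetic acid by the sequence of step 17, would give the fluoronitroaryl seco compound F18. Cs2CO3 in DMF at high dilution should effect intramolecular SNAr of the C9 alkoxide to the nitro-substituted macrocyclic ether F19. Reduction with Zn and NH4Cl would give the macrocyclic aniline F20, and reductive deamination with t-BuONO in THF comes back to the route at 28.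

Further compounds
F1 | step 7 | 4-benzyl-3-[(2E,4S,6R)-7-bromo-4,6-dimethylhept-2-enoyl]oxazolidin-2-one (auxiliary stereochemistry not shown here or in F2) | BrC[C@H](C)C[C@H](C)/C=C/C(=O)N1C(Cc2ccccc2)COC1=O
F2 | step 7 | 4-benzyl-3-[(3R,4S,6R)-7-bromo-3-ethenyl-4,6-dimethylheptanoyl]oxazolidin-2-one | BrC[C@H](C)C[C@H](C)[C@@H](C=C)CC(=O)N1C(Cc2ccccc2)COC1=O
F3 | step 7 | methyl (3R,4S,6R)-7-bromo-3-ethenyl-4,6-dimethylheptanoate | BrC[C@H](C)C[C@H](C)[C@@H](C=C)CC(=O)OC
F4 | step 7 | methyl (1R,2R,3S,5R)-2-ethenyl-3,5-dimethylcyclohexane-1-carboxylate | COC(=O)[C@@H]1C[C@H](C)C[C@H](C)[C@H]1C=C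
F5 | step 7 | methyl (1R,2R,3S,5R)-2-(2-hydroxyethyl)-3,5-dimethylcyclohexane-1-carboxylate | COC(=O)[C@@H]1C[C@H](C)C[C@H](C)[C@H]1CCO
F6 | step 7 | methyl (1R,2R,3S,5R)-3,5-dimethyl-2-(2-oxoethyl)cyclohexane-1-carboxylate | COC(=O)[C@@H]1C[C@H](C)C[C@H](C)[C@H]1CC=O
F7 | step 13 | ethyl (2E,4E)-5-[(1S,2R,3S,5R)-2-{(2E)-2-[(2R)-2-(methoxymethyl)pyrrolidin-1-ylimino]ethyl}-3,5-dimethylcyclohexyl]penta-2,4-dienoate | CCOC(=O)/C=C/C=C/[C@@H]1C[C@H](C)C[C@H](C)[C@H]1C/C=N/N1CCC[C@@H]1COC
F8 | step 13 | (2E,4E)-dienol from reduction of F7 | OC/C=C/C=C/[C@@H]1C[C@H](C)C[C@H](C)[C@H]1C/C=N/N1CCC[C@@H]1COC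
F9 | step 13 | tert-butyldimethylsilyl ether of F8 | CC(C)(C)[Si](C)(C)OC/C=C/C=C/[C@@H]1C[C@H](C)C[C@H](C)[C@H]1C/C=N/N1CCC[C@@H]1COC
F10 | step 13 | 2-[(1R,2S,4R,6S)-2-[(1E,3E)-5-(tert-butyldimethylsilyloxy)penta-1,3-dien-1-yl]-4,6-dimethylcyclohexyl]acetaldehyde | CC(C)(C)[Si](C)(C)OC/C=C/C=C/[C@@H]1C[C@H](C)C[C@H](C)[C@H]1CC=O
F11 | step 13 | benzoyloxy enal with (E,E)-silyloxypentadienyl diene | CC(C)(C)[Si](C)(C)OC/C=C/C=C/[C@@H]1C[C@H](C)C[C@H](C)[C@H]1[C@H](OC(=O)c1ccccc1)/C=C/C=O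
F12 | step 13 | tricyclic aldehyde with 7-(silyloxymethyl) group cis to C4a (C7 epimeric to 30; other core centres as in 30) | CC(C)(C)[Si](C)(C)OC[C@H]1C=C[C@H]2[C@@H]3C[C@H](C)C[C@H](C)[C@H]3[C@H](OC(=O)c4ccccc4)[C@@H]2[C@H]1C=O
F13 | step 13 | β-keto ester from F12 | CC(C)(C)[Si](C)(C)OC[C@H]1C=C[C@H]2[C@@H]3C[C@H](C)C[C@H](C)[C@H]3[C@H](OC(=O)c4ccccc4)[C@@H]2[C@H]1C(=O)CC(=O)OCC
F14 | step 13 | 7-(hydroxymethyl)-9-hydroxy β-keto ester | OC[C@H]1C=C[C@H]2[C@@H]3C[C@H](C)C[C@H](C)[C@H]3[C@H](O)[C@@H]2[C@H]1C(=O)CC(=O)OCC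
F15 | step 13 | 7-formyl β-keto ester with formyl cis to C4a | O=C[C@H]1C=C[C@H]2[C@@H]3C[C@H](C)C[C@H](C)[C@H]3[C@H](O)[C@@H]2[C@H]1C(=O)CC(=O)OCC
F16 | step 13 | 7-formyl β-keto ester epimerised at C7 (core as in 30) | O=C[C@@H]1C=C[C@H]2[C@@H]3C[C@H](C)C[C@H](C)[C@H]3[C@H](O)[C@@H]2[C@H]1C(=O)CC(=O)OCC
F17 | step 19 | 1-bromo-3-(4-fluoro-3-nitrophenyl)propan-2-one | BrCC(=O)Cc1ccc(F)c([N+](=O)[O-])c1
F18 | step 19 | ethyl 2-[(7-ethenyl-9-hydroxy-1,3-dimethyl-decahydrofluoren-8-yl)carbonyl]-5-(4-fluoro-3-nitrophenyl)-4-oxopentanoate | C=C[C@@H]1C=C[C@H]2[C@@H]3C[C@H](C)C[C@H](C)[C@H]3[C@H](O)[C@@H]2[C@H]1C(=O)C(CC(=O)Cc4ccc(F)c([N+](=O)[O-])c4)C(=O)OCC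
F19 | step 19 | nitro-substituted macrocyclic aryl ether keto ester | C=C[C@@H]1C=C[C@H]2[C@@H]3C[C@H](C)C[C@H](C)[C@H]3[C@@H]3Oc4ccc(cc4[N+](=O)[O-])CC(=O)CC(C(=O)OCC)C(=O)[C@@H]1[C@H]23
F20 | step 19 | amino-substituted macrocyclic aryl ether keto ester | C=C[C@@H]1C=C[C@H]2[C@@H]3C[C@H](C)C[C@H](C)[C@H]3[C@@H]3Oc4ccc(cc4N)CC(=O)CC(C(=O)OCC)C(=O)[C@@H]1[C@H]23
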